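**Plan**

Cuts: (a) the depside bond C(=O)–O–C4' between the ring A acid and the ring B phenol. (b) The ArCH2–C(=O) bond of the ring A 2-oxoheptyl arm and the C(=O)–pentyl bond of the ring B arm. (c) In ring B, together, C1'–CO2Me and C6'–CH2.
Enabling feature: in ring B the ester carbon on C1' and the side-chain CH2 on C6' are ortho neighbours, and C1' has the C2' methoxy group on its other side. Both carbon substituents can therefore be delivered at once to the C1'≡C6' triple bond of a 3-alkoxyaryne by a malonate whose C–C sigma bond opens.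
Forward: neither benzene ring is built. Ring B comes from 5-bromovanillin (CHO becomes the C4' oxygen, Br marks C6' for silicon, the phenol oxygen on C1' becomes the triflate). Ring A comes from methyl 2-hydroxy-4-methoxy-6-methylbenzoate.
Order: silyl triflate, aryne/malonate insertion, acetate arm to N-methoxy-N-methylamide to pentyl ketone, debenzylation. In parallel: lateral acylation of the ring A toluate, ketal, saponification. Then esterification and a one-flask deprotection.
Stereochemistry: gustastatin has no stereocentre and no configured double bond, so nothing has to be set. Control is needed only over regiochemistry (aryne) and chemoselectivity (two esters).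

Key step: step 7

Remark on the chemistry: C1–C6 denote ring A (C1 bears the depside carbonyl) and C1'–C6' denote ring B (C1' bears CO2Me, C4' the depside oxygen). Commercial 5-bromovanillin is used because its bromine already sits on the carbon that must carry silicon, so no directed metalation has to choose between ring positions.

**Step 1**
Reactants: 1 5-bromovanillin (3-bromo-4-hydroxy-5-methoxybenzaldehyde)
Product: 2 3-bromo-5-methoxy-4-(methoxymethoxy)benzaldehyde
Conditions: MOMCl, iPr2NEt, CH2Cl2, 0 °C to rt
Reagents that add atoms: chloromethyl methyl ether, COCCl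
Why: Williamson-type O-alkylation of the acidic phenol masks the oxygen that will later carry the triflate, and an ether (unlike an acyl group) keeps the ring electron-rich enough for aryl migration in step 2.

**Step 2**
Reactants: 2 3-bromo-5-methoxy-4-(methoxymethoxy)benzaldehyde
Product: 4 3-bromo-5-methoxy-4-(methoxymethoxy)phenol, via aryl formate 3 (not isolated)
Conditions: mCPBA, CH2Cl2, 0 °C to rt; concentrate; K2CO3 (cat.), MeOH, rt
Reagents that add atoms: 3-chloroperbenzoic acid, O=C(OO)c1cccc(Cl)c1
Why: Baeyer-Villiger oxidation of a benzaldehyde with a para alkoxy donor proceeds by aryl rather than hydride migration, and base-catalysed methanolysis then cleaves the formate without touching the MOM ether or the aryl bromide.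

**Step 3**
Reactants: 4 3-bromo-5-methoxy-4-(methoxymethoxy)phenol
Product: 5 5-(benzyloxy)-1-bromo-3-methoxy-2-(methoxymethoxy)benzene
Conditions: BnBr, K2CO3, DMF, rt
Reagents that add atoms: benzyl bromide, BrCc1ccccc1
Why: Williamson etherification of the only free phenol installs a group that tolerates cold n-BuLi, fluoride, AlMe3 and the Grignard reagent and is later removed by hydrogenolysis.

**Step 4**
Reactants: 5 5-(benzyloxy)-1-bromo-3-methoxy-2-(methoxymethoxy)benzene
Product: 6 4-(benzyloxy)-2-bromo-6-methoxyphenol
Conditions: conc. HCl (cat.), MeOH, 50 °C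
Reagents that add atoms: none
Why: Acid-catalysed acetal exchange with methanol removes only the MOM group, because aryl benzyl and aryl methyl ethers are inert to dilute HCl.

**Step 5**
Reactants: 6 4-(benzyloxy)-2-bromo-6-methoxyphenol
Product: 7 [4-(benzyloxy)-2-bromo-6-methoxyphenoxy]trimethylsilane
Conditions: HMDS, THF, 70 °C; evaporate
Reagents that add atoms: hexamethyldisilazane, C[Si](C)(C)N[Si](C)(C)C
Why: O-silylation of a phenol with HMDS needs no added base and leaves only a volatile by-product, so the moisture-sensitive silyl ether can be used after simple evaporation.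

**Step 6**
Reactants: 7 [4-(benzyloxy)-2-bromo-6-methoxyphenoxy]trimethylsilane
Product: 9 4-(benzyloxy)-2-methoxy-6-(trimethylsilyl)phenyl trifluoromethanesulfonate, via lithium phenoxide 8 (not isolated)
Conditions: n-BuLi, THF, −100 to −80 °C; then Tf2O, −100 to −80 °C
Reagents that add atoms: trifluoromethanesulfonic anhydride, O=S(=O)(C(F)(F)F)OS(=O)(=O)C(F)(F)F
Why: Bromine-lithium exchange outruns any benzylic or ring deprotonation, the aryllithium takes the silyl group from the neighbouring oxygen (retro-Brook 1,3 O-to-C shift), and Tf2O traps the resulting phenoxide, which is the standard route to ortho-silylaryl triflates.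

**Step 7**
Reactants: 9 4-(benzyloxy)-2-methoxy-6-(trimethylsilyl)phenyl trifluoromethanesulfonate; 10 dimethyl malonate
Product: 12 methyl 4-(benzyloxy)-2-methoxy-6-(2-methoxy-2-oxoethyl)benzoate, via aryne 11 (not isolated)
Conditions: 10 (1.2 equiv), CsF (3 equiv), MeCN (0.1 M), 80 °C
Reagents that add atoms: none
Why: Fluoride attacks silicon and triflate departs to give aryne 11, and the malonate carbanion adds to the aryne carbon remote from OMe (future C6') because the inductively withdrawing C2' methoxy group polarises the triple bond and stabilises the aryl anion developing next to it (future C1'). This anion attacks one ester carbonyl of the newly attached malonyl unit (4-exo-trig) to form a benzocyclobutenoxide, which fragments by retro-Claisen-type C–C cleavage into the aryl ester and an arylacetate enolate, so the four-membered ring is transient and no ring remains in 12. The enolate is protonated by fresh malonate, which carries the anion chain forward. The closest known reaction type is the acyl-alkylation of arynes, that is, fluoride-triggered aryne insertion into the C–C sigma bond of malonates and beta-keto esters, and no stereocentre is formed. The step needs regioselectivity, which the 3-alkoxy group of the aryne secures (the 5-benzyloxy group is one position further from the triple bond and cannot override it), and it needs insertion to win over plain alpha-arylation, which the intramolecular acyl capture at moderate dilution favours. The symmetrical diester is chosen because a beta-keto ester would pass its ketone acyl group, not an ester, to C1'.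

**Step 8**
Reactants: 12 methyl 4-(benzyloxy)-2-methoxy-6-(2-methoxy-2-oxoethyl)benzoate
Product: 13 methyl 4-(benzyloxy)-2-methoxy-6-{2-[methoxy(methyl)amino]-2-oxoethyl}benzoate
Conditions: MeNH(OMe)·HCl, AlMe3, CH2Cl2, 0 °C to rt; quench 1 M HCl, 0 °C
Reagents that add atoms: N,O-dimethylhydroxylamine hydrochloride, CNOC.Cl
Why: Weinreb aminolysis with the aluminium amide reaches only the unhindered acetate ester, because the benzoate carbonyl is shielded by two ortho substituents.

**Step 9**
Reactants: 13 methyl 4-(benzyloxy)-2-methoxy-6-{2-[methoxy(methyl)amino]-2-oxoethyl}benzoate; 14 pentylmagnesium bromide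
Product: 15 methyl 4-(benzyloxy)-2-methoxy-6-(2-oxoheptyl)benzoate
Conditions: 14 (2.2 equiv), THF, −20 to 0 °C; quench cold 1 M HCl
Reagents that add atoms: none
Why: In the Weinreb ketone synthesis the Grignard reagent adds once to give a chelated magnesium adduct that collapses to the ketone only on quench, and the di-ortho-substituted methyl benzoate is too hindered to react at this temperature.

**Step 10**
Reactants: 15 methyl 4-(benzyloxy)-2-methoxy-6-(2-oxoheptyl)benzoate
Product: 16 methyl 4-hydroxy-2-methoxy-6-(2-oxoheptyl)benzoate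
Conditions: H2 (1 atm), Pd/C (10 wt %), EtOAc, rt
Reagents that add atoms: none
Why: Catalytic hydrogenolysis cleaves the benzylic C–O bond under conditions that leave the non-conjugated ketone, the ester and the aryl methyl ether unchanged.

**Step 11**
Reactants: 17 hexanoyl chloride
Product: 18 N-methoxy-N-methylhexanamide
Conditions: MeNH(OMe)·HCl, Et3N (2.2 equiv), CH2Cl2, 0 °C to rt
Reagents that add atoms: N,O-dimethylhydroxylamine hydrochloride, CNOC.Cl
Why: N-acylation of the liberated amine by an acid chloride (Schotten-Baumann type) is the standard preparation of a Weinreb amide.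

**Step 12**
Reactants: 19 methyl 2-hydroxy-4-methoxy-6-methylbenzoate
Product: 20 methyl 2-(benzyloxy)-4-methoxy-6-methylbenzoate
Conditions: BnBr, K2CO3, DMF, 60 °C
Reagents that add atoms: benzyl bromide, BrCc1ccccc1
Why: Williamson etherification with gentle heating overcomes the hydrogen bond of the phenol to the ester and removes the acidic proton before the lithiation.

**Step 13**
Reactants: 20 methyl 2-(benzyloxy)-4-methoxy-6-methylbenzoate; 18 N-methoxy-N-methylhexanamide
Product: 21 methyl 2-(benzyloxy)-4-methoxy-6-(2-oxoheptyl)benzoate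
Conditions: LDA (2.1 equiv), THF, −78 °C; then 18, −78 °C; quench cold 1 M HCl
Reagents that add atoms: none
Why: Lateral lithiation of the ortho-toluate gives an ester-stabilised benzylic anion, and its acylation by a Weinreb amide stops at the chelated adduct, so neither over-addition nor enolate attack on the ester can occur before the quench.

**Step 14**
Reactants: 21 methyl 2-(benzyloxy)-4-methoxy-6-(2-oxoheptyl)benzoate
Product: 22 methyl 2-(benzyloxy)-4-methoxy-6-[(2-pentyl-1,3-dioxolan-2-yl)methyl]benzoate
Conditions: TMSOCH2CH2OTMS, TMSOTf (10 mol %), CH2Cl2, −78 to −20 °C; pyridine quench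
Reagents that add atoms: 1,2-bis(trimethylsilyloxy)ethane, C[Si](C)(C)OCCO[Si](C)(C)C
Why: Noyori ketalisation runs cold and aprotic, which avoids heat- and acid-promoted enol lactonisation of the keto ester, and it masks the ketone that would otherwise close onto the activated carboxyl group in step 16 to form an isocoumarin.

**Step 15**
Reactants: 22 methyl 2-(benzyloxy)-4-methoxy-6-[(2-pentyl-1,3-dioxolan-2-yl)methyl]benzoate
Product: 23 2-(benzyloxy)-4-methoxy-6-[(2-pentyl-1,3-dioxolan-2-yl)methyl]benzoic acid
Conditions: KOH, DMSO–H2O, 90 °C; then cold 1 M HCl to pH 4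
Reagents that add atoms: potassium hydroxide, [K+].[OH-]
Why: Saponification of a di-ortho-substituted benzoate needs poorly solvated hydroxide in hot aqueous DMSO, conditions to which the ketal and both ethers are inert, and the cautious acidification spares the ketal.

**Step 16**
Reactants: 23 2-(benzyloxy)-4-methoxy-6-[(2-pentyl-1,3-dioxolan-2-yl)methyl]benzoic acid; 16 methyl 4-hydroxy-2-methoxy-6-(2-oxoheptyl)benzoate
Product: 24 3-methoxy-4-(methoxycarbonyl)-5-(2-oxoheptyl)phenyl 2-(benzyloxy)-4-methoxy-6-[(2-pentyl-1,3-dioxolan-2-yl)methyl]benzoate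
Conditions: DCC, DMAP (0.3 equiv), CH2Cl2, rt
Reagents that add atoms: none
Why: In the Steglich esterification DMAP takes the acyl group from the O-acylisourea and passes it to the unhindered, fairly acidic C4' phenol, the usual way to para-depsides, while the ketone and methyl ester of 16 are spectators.

**Step 17**
Reactants: 24 3-methoxy-4-(methoxycarbonyl)-5-(2-oxoheptyl)phenyl 2-(benzyloxy)-4-methoxy-6-[(2-pentyl-1,3-dioxolan-2-yl)methyl]benzoate
Product: 26 gustastatin, via O-benzylgustastatin 25 (not isolated)
Conditions: 1 M aq HCl, THF, rt; then Pd/C (10 wt %), H2 (1 atm), same flask, rt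
Reagents that add atoms: water, O
Why: Acetal hydrolysis frees the ring A ketone and hydrogenolysis in the same acidic medium frees the C2 phenol, while the hindered depside and methyl esters resist dilute acid at rt and the non-conjugated ketones are not reduced over Pd/C.

**Compound list**
1 | 5-bromovanillin (3-bromo-4-hydroxy-5-methoxybenzaldehyde) | COc1cc(C=O)cc(Br)c1O | starting material
2 | 3-bromo-5-methoxy-4-(methoxymethoxy)benzaldehyde | COCOc1c(Br)cc(C=O)cc1OC | intermediate
3 | 3-bromo-5-methoxy-4-(methoxymethoxy)phenyl formate | COCOc1c(Br)cc(OC=O)cc1OC | intermediate (not isolated)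
4 | 3-bromo-5-methoxy-4-(methoxymethoxy)phenol | COCOc1c(Br)cc(O)cc1OC | intermediate
5 | 5-(benzyloxy)-1-bromo-3-methoxy-2-(methoxymethoxy)benzene | COCOc1c(Br)cc(OCc2ccccc2)cc1OC | intermediate
6 | 4-(benzyloxy)-2-bromo-6-methoxyphenol | COc1cc(OCc2ccccc2)cc(Br)c1O | intermediate
7 | [4-(benzyloxy)-2-bromo-6-methoxyphenoxy]trimethylsilane | COc1cc(OCc2ccccc2)cc(Br)c1O[Si](C)(C)C | intermediate
8 | lithium 4-(benzyloxy)-2-methoxy-6-(trimethylsilyl)phenoxide | [Li+].[O-]c1c(OC)cc(OCc2ccccc2)cc1[Si](C)(C)C | intermediate (not isolated)
9 | 4-(benzyloxy)-2-methoxy-6-(trimethylsilyl)phenyl trifluoromethanesulfonate | COc1cc(OCc2ccccc2)cc([Si](C)(C)C)c1OS(=O)(=O)C(F)(F)F | intermediate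
10 | dimethyl malonate | COC(=O)CC(=O)OC | starting material
11 | 1-(benzyloxy)-3-methoxy-4,5-didehydrobenzene (5-benzyloxy-3-methoxybenzyne) | COC1=CC(OCc2ccccc2)=CC#C1 | intermediate (not isolated)
12 | methyl 4-(benzyloxy)-2-methoxy-6-(2-methoxy-2-oxoethyl)benzoate | COC(=O)Cc1cc(OCc2ccccc2)cc(OC)c1C(=O)OC | intermediate
13 | methyl 4-(benzyloxy)-2-methoxy-6-{2-[methoxy(methyl)amino]-2-oxoethyl}benzoate | CON(C)C(=O)Cc1cc(OCc2ccccc2)cc(OC)c1C(=O)OC | intermediate
14 | pentylmagnesium bromide | CCCCC[Mg]Br | starting material
15 | methyl 4-(benzyloxy)-2-methoxy-6-(2-oxoheptyl)benzoate | CCCCCC(=O)Cc1cc(OCc2ccccc2)cc(OC)c1C(=O)OC | intermediate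
16 | methyl 4-hydroxy-2-methoxy-6-(2-oxoheptyl)benzoate | CCCCCC(=O)Cc1cc(O)cc(OC)c1C(=O)OC | intermediate
17 | hexanoyl chloride | CCCCCC(=O)Cl | starting material
18 | N-methoxy-N-methylhexanamide | CCCCCC(=O)N(C)OC | intermediate
19 | methyl 2-hydroxy-4-methoxy-6-methylbenzoate | COc1cc(C)c(C(=O)OC)c(O)c1 | starting material
20 | methyl 2-(benzyloxy)-4-methoxy-6-methylbenzoate | COc1cc(C)c(C(=O)OC)c(OCc2ccccc2)c1 | intermediate
21 | methyl 2-(benzyloxy)-4-methoxy-6-(2-oxoheptyl)benzoate | CCCCCC(=O)Cc1cc(OC)cc(OCc2ccccc2)c1C(=O)OC | intermediate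
22 | methyl 2-(benzyloxy)-4-methoxy-6-[(2-pentyl-1,3-dioxolan-2-yl)methyl]benzoate | CCCCCC1(Cc2cc(OC)cc(OCc3ccccc3)c2C(=O)OC)OCCO1 | intermediate
23 | 2-(benzyloxy)-4-methoxy-6-[(2-pentyl-1,3-dioxolan-2-yl)methyl]benzoic acid | CCCCCC1(Cc2cc(OC)cc(OCc3ccccc3)c2C(=O)O)OCCO1 | intermediate
24 | 3-methoxy-4-(methoxycarbonyl)-5-(2-oxoheptyl)phenyl 2-(benzyloxy)-4-methoxy-6-[(2-pentyl-1,3-dioxolan-2-yl)methyl]benzoate | CCCCCC1(Cc2cc(OC)cc(OCc3ccccc3)c2C(=O)Oc2cc(CC(=O)CCCCC)c(C(=O)OC)c(OC)c2)OCCO1 | intermediate
25 | O-benzylgustastatin, 3-methoxy-4-(methoxycarbonyl)-5-(2-oxoheptyl)phenyl 2-(benzyloxy)-4-methoxy-6-(2-oxoheptyl)benzoate | CCCCCC(=O)Cc1cc(OC)cc(OCc2ccccc2)c1C(=O)Oc1cc(CC(=O)CCCCC)c(C(=O)OC)c(OC)c1 | intermediate (not isolated)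
26 | gustastatin, 3-methoxy-4-(methoxycarbonyl)-5-(2-oxoheptyl)phenyl 2-hydroxy-4-methoxy-6-(2-oxoheptyl)benzoate | CCCCCC(=O)Cc1cc(OC)cc(O)c1C(=O)Oc1cc(CC(=O)CCCCC)c(C(=O)OC)c(OC)c1 | target

**Step count and risks**

Total step count: 17.
Longest linear sequence: 12 (steps 1–10, 16, 17).

Steps most likely to fail:

**Step 7 (aryne insertion).**
- What may go wrong: proton transfer to the aryl anion before it reaches the ester carbonyl (plain alpha-arylation of the malonate), a second arylation of the product enolate, or erosion of the regioselectivity of addition.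
- Fallback: it sets out from 6, comes back at 12, and forms the same two bonds one after the other by palladium catalysis. Tf2O and pyridine in CH2Cl2 convert 6 into 4-(benzyloxy)-2-bromo-6-methoxyphenyl trifluoromethanesulfonate F1. The Reformatsky reagent bromo(2-methoxy-2-oxoethyl)zinc F2, made from methyl bromoacetate and zinc dust in THF, is coupled at the C–Br bond with Pd(dba)2 and P(t-Bu)3, a catalyst that prefers bromide to triflate. This gives methyl 2-[5-(benzyloxy)-3-methoxy-2-(trifluoromethylsulfonyloxy)phenyl]acetate F3. Methoxycarbonylation of the triflate (Pd(OAc)2, dppp, CO, MeOH, Et3N, DMF, 70 °C) then gives 12.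

**Step 16 (depside esterification).**
- What may go wrong: slow acyl transfer from the di-ortho-substituted acid, O-to-N acyl shift of the activated acid to an unreactive N-acylurea, or attack of a ketal oxygen on the activated carboxyl group with loss of the protecting group.
- Fallback: it sets out from 19, uses 18 and 16 as partners, and comes back at 26. It replaces carboxyl activation by photochemical ketene generation and needs no protecting group on ring A. KOH in aqueous ethanol at reflux gives 2-hydroxy-4-methoxy-6-methylbenzoic acid F4. Acetone, trifluoroacetic anhydride and trifluoroacetic acid give 7-methoxy-2,2,5-trimethyl-4H-1,3-benzodioxin-4-one F5. Lateral lithiation with LDA at −78 °C and acylation with 18 give 7-methoxy-2,2-dimethyl-5-(2-oxoheptyl)-4H-1,3-benzodioxin-4-one F6. Irradiation of F6 at 300 nm in CH2Cl2 in the presence of 16 expels acetone to give the quinoketene 3-methoxy-6-(oxomethylidene)-5-(2-oxoheptyl)cyclohexa-2,4-dien-1-one F7. The phenol 16 captures F7 to give 26 directly.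

**Step 9 (Grignard addition).**
- What may go wrong: deprotonation of the doubly activated benzylic CH2 group by the Grignard reagent instead of addition, followed by attack of the amide enolate oxygen on the neighbouring ester.
- Fallback: it sets out from 12, comes back at 15, and uses a non-basic organozinc acylation. LiOH (1 equiv) in THF–H2O at 0 °C saponifies only the acetate ester to give 2-[5-(benzyloxy)-3-methoxy-2-(methoxycarbonyl)phenyl]acetic acid F8. EtSH, DCC and DMAP give methyl 4-(benzyloxy)-2-[2-(ethylsulfanyl)-2-oxoethyl]-6-methoxybenzoate F9. Fukuyama coupling with commercial pentylzinc bromide and PdCl2(PPh3)2 in toluene–THF at rt gives 15.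

**Further compounds**
F1 | step 7 | 4-(benzyloxy)-2-bromo-6-methoxyphenyl trifluoromethanesulfonate | COc1cc(OCc2ccccc2)cc(Br)c1OS(=O)(=O)C(F)(F)F
F2 | step 7 | bromo(2-methoxy-2-oxoethyl)zinc | COC(=O)C[Zn]Br
F3 | step 7 | methyl 2-[5-(benzyloxy)-3-methoxy-2-(trifluoromethylsulfonyloxy)phenyl]acetate | COC(=O)Cc1cc(OCc2ccccc2)cc(OC)c1OS(=O)(=O)C(F)(F)F
F4 | step 16 | 2-hydroxy-4-methoxy-6-methylbenzoic acid | COc1cc(C)c(C(=O)O)c(O)c1
F5 | step 16 | 7-methoxy-2,2,5-trimethyl-4H-1,3-benzodioxin-4-one | COc1cc(C)c2C(=O)OC(C)(C)Oc2c1
F6 | step 16 | 7-methoxy-2,2-dimethyl-5-(2-oxoheptyl)-4H-1,3-benzodioxin-4-one | CCCCCC(=O)Cc1cc(OC)cc2OC(C)(C)OC(=O)c12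
F7 | step 16 | 3-methoxy-6-(oxomethylidene)-5-(2-oxoheptyl)cyclohexa-2,4-dien-1-one | CCCCCC(=O)CC1=CC(OC)=CC(=O)C1=C=O
F8 | step 9 | 2-[5-(benzyloxy)-3-methoxy-2-(methoxycarbonyl)phenyl]acetic acid | OC(=O)Cc1cc(OCc2ccccc2)cc(OC)c1C(=O)OC
F9 | step 9 | methyl 4-(benzyloxy)-2-[2-(ethylsulfanyl)-2-oxoethyl]-6-methoxybenzoate | CCSC(=O)Cc1cc(OCc2ccccc2)cc(OC)c1C(=O)OC
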